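**Strategy**

Everything rests on opening the dihydrofuran ring of the benzofuran core at two bonds, C3–CH2OH and O1–C2. In that ring C3 carries a one-carbon hydroxymethyl arm while the adjacent C2 carries the ring oxygen and the electron-rich 3,4-dimethoxyphenyl ring: the imprint of formaldehyde adding across a stilbene C=C whose benzylic cation is trapped by an ortho phenol. A single chiral-acid-catalysed Prins addition with phenol capture therefore makes the C–C bond, the C–O bond, the five-membered ring and both stereocentres. Its substrate is an E-stilbene whose ring A bears the free phenol beside the alkene, a silylated phenol (the later C7–OH) and the methyl acrylate arm.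

Key step: step 5

Remark on the chemistry: which antipode of the chiral acid leads to the (2R,3S) series cannot be foretold; the one that does is found in a first screen, and the route is written for it.

Remark on the chemistry: in the open-chain compounds ring A is numbered from the acrylate-bearing carbon (C1); its O3 becomes the C7 oxygen and its O4 becomes O1 of the benzofuran.

Design notes:
- The aldehyde is homologated with a stabilised ylide, which needs no base, so no catechol dianion is involved.
- The silyl group is put on before the Heck coupling, while the hindered oxygen sits next to the bulky iodine, so no free catechol meets palladium.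
- A tert-butyldimethylsilyl ether is chosen because hydroxide removes it in the same flask as the methyl ester.

**Route**

Step 1
Reactants: 1 5-iodovanillin (4-hydroxy-3-iodo-5-methoxybenzaldehyde)
Product: 2 3,4-dihydroxy-5-iodobenzaldehyde
Conditions: AlCl3 (1.1 equiv), pyridine (4.4 equiv), CH2Cl2, reflux; then 2 M HCl
Reagents that add atoms: none
Why: Chelation-assisted aryl methyl ether cleavage (AlCl3–pyridine demethylation of an ortho-hydroxyanisole): aluminium bound at the free C4 oxygen activates only the neighbouring methoxy group, whose methyl is taken up by pyridine, so the aldehyde and the aryl iodide are left alone.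

Step 2
Reactants: 2 3,4-dihydroxy-5-iodobenzaldehyde; 3 methyl (triphenylphosphoranylidene)acetate
Product: 4 methyl (E)-3-(3,4-dihydroxy-5-iodophenyl)prop-2-enoate
Conditions: ylide (1.5 equiv), toluene, 80 °C
Reagents that add atoms: none
Why: Wittig olefination with an ester-stabilised ylide, which needs no added base, tolerates the free catechol and the aryl iodide, and should give the E-acrylate as stabilised ylides do with aryl aldehydes.

Step 3
Reactants: 4 methyl (E)-3-(3,4-dihydroxy-5-iodophenyl)prop-2-enoate
Product: 5 methyl (E)-3-[3-(tert-butyldimethylsilyloxy)-4-hydroxy-5-iodophenyl]prop-2-enoate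
Conditions: TBSCl (1.05 equiv), imidazole (2.5 equiv), DMF, 0 °C to rt
Reagents that add atoms: tert-butyldimethylsilyl chloride, CC(C)(C)[Si](C)(C)Cl
Why: Silyl ether formation on the less hindered hydroxyl of a catechol: the C3–OH has only a hydrogen and the other hydroxyl as neighbours, whereas the C4–OH is wedged between that hydroxyl and the large iodine atom and is the more acidic, less nucleophilic oxygen (para to the acrylate), so the bulky silyl chloride should go to O3, and a silyl group that reaches O4 can drift back by 1,2 O-to-O migration.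

Step 4
Reactants: 5 methyl (E)-3-[3-(tert-butyldimethylsilyloxy)-4-hydroxy-5-iodophenyl]prop-2-enoate; 6 3,4-dimethoxystyrene
Product: 7 methyl (E)-3-{3-(tert-butyldimethylsilyloxy)-5-[(E)-2-(3,4-dimethoxyphenyl)ethenyl]-4-hydroxyphenyl}prop-2-enoate
Conditions: Pd(OAc)2 (5 mol%), P(o-tol)3 (10 mol%), Et3N (3 equiv), DMF, 90 °C, argon
Reagents that add atoms: none
Why: Mizoroki–Heck coupling: the aryl iodide adds oxidatively to zerovalent palladium formed from Pd(OAc)2, the terminal styrene inserts with the aryl group on its CH2 carbon and syn β-hydride elimination gives the E-stilbene, while the 1,2-disubstituted, electron-poor acrylate C=C of 5 is a far slower acceptor and the aryl silyl ether tolerates the amine base.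

Step 5
Reactants: 7 methyl (E)-3-{3-(tert-butyldimethylsilyloxy)-5-[(E)-2-(3,4-dimethoxyphenyl)ethenyl]-4-hydroxyphenyl}prop-2-enoate; 8 formaldehyde (charged as paraformaldehyde)
Product: 10 methyl (E)-3-[(2R,3S)-7-(tert-butyldimethylsilyloxy)-2-(3,4-dimethoxyphenyl)-3-(hydroxymethyl)-2,3-dihydro-1-benzofuran-5-yl]prop-2-enoate, via benzylic cation 9 (not isolated)
Conditions: (CH2O)n (5 equiv), imidodiphosphorimidate Brønsted acid (BINOL-derived, N-triflyl, 5 mol%) of the handedness that delivers (2R,3S)-10, CHCl3, −20 to 0 °C; then Et3N, aq. NaHCO3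
Reagents that add atoms: none
Why: Proposed new method: the confined chiral acid cracks paraformaldehyde and protonates monomeric formaldehyde 8, which is attacked by the ring-A-bound alkene carbon of 7 (the later C3) so that the charge lands on the neighbouring carbon as cation 9, stabilised by the para-methoxy group of the dimethoxyphenyl ring and paired with the chiral anion; the phenol oxygen then closes onto this carbon and returns the proton to the catalyst. The closest known reaction types are the chiral-Brønsted-acid-catalysed intermolecular Prins reaction of styrenes with formaldehyde and the 5-endo halo- or seleno-etherification of 2-hydroxystilbenes, here merged so that an internal phenol replaces the second formaldehyde as the cation trap. The dihydrofuran ring (O1, C2, C3, C3a, C7a) closes through the O1–C2 bond in a formally 5-endo-trig mode, which is permissible because the acceptor is a free, planar benzylic cation and not a polarised alkene. C3 is set by the catalyst, whose chiral anion pocket must present formaldehyde to the Si face of that alkene carbon (giving 3S), and C2 is set by the substrate, because the phenol adds anti to the new C–C bond on the rotamer that keeps the aryl group and CH2OH trans (2R), a preference backed by reversible C2–O1 ionisation that can only drain a cis isomer into the trans one without touching C3. The step needs C–C bond formation at C3 and not C2, reaction at the stilbene and not at the acrylate or the arenes, and formaldehyde addition ahead of plain protonation of the alkene: the 4-methoxy group makes the C2 cation the better one while the acrylate para to the phenol weakens the ortho-hydroxyl stabilisation of the alternative cation and deactivates ring A and its own C=C, and an excess of formaldehyde at low temperature keeps the acid tied up as its formaldehyde adduct so that direct hydroalkoxylation and 1,3-dioxane formation are held back.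

Step 6
Reactants: 10 methyl (E)-3-[(2R,3S)-7-(tert-butyldimethylsilyloxy)-2-(3,4-dimethoxyphenyl)-3-(hydroxymethyl)-2,3-dihydro-1-benzofuran-5-yl]prop-2-enoate
Product: 12 (E)-3-[(2R,3S)-2-(3,4-dimethoxyphenyl)-7-hydroxy-3-(hydroxymethyl)-2,3-dihydro-1-benzofuran-5-yl]prop-2-enoic acid, via phenol methyl ester 11 (not isolated)
Conditions: LiOH·H2O (6 equiv), THF/MeOH/H2O (3:1:1), degassed, rt to 40 °C; then 1 M HCl to pH 3, 0 °C
Reagents that add atoms: lithium hydroxide, [Li+].[OH-]
Why: Base-mediated aryl silyl ether cleavage followed by saponification: hydroxide first removes the silyl group from the phenol oxygen (a good leaving group from silicon) and then hydrolyses the methyl ester, while neither stereocentre carries an acidic hydrogen and the E-acrylate, the primary alcohol and the benzylic ether are inert to base, so the (2R,3S) configuration should be carried unchanged into the acid.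

**Compound list**

1 | 5-iodovanillin (4-hydroxy-3-iodo-5-methoxybenzaldehyde) | COc1cc(C=O)cc(I)c1O | starting material
2 | 3,4-dihydroxy-5-iodobenzaldehyde | O=Cc1cc(O)c(O)c(I)c1 | intermediate
3 | methyl (triphenylphosphoranylidene)acetate | COC(=O)C=P(c1ccccc1)(c1ccccc1)c1ccccc1 | starting material
4 | methyl (E)-3-(3,4-dihydroxy-5-iodophenyl)prop-2-enoate | COC(=O)/C=C/c1cc(O)c(O)c(I)c1 | intermediate
5 | methyl (E)-3-[3-(tert-butyldimethylsilyloxy)-4-hydroxy-5-iodophenyl]prop-2-enoate | COC(=O)/C=C/c1cc(O[Si](C)(C)C(C)(C)C)c(O)c(I)c1 | intermediate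
6 | 3,4-dimethoxystyrene | COc1ccc(C=C)cc1OC | starting material
7 | methyl (E)-3-{3-(tert-butyldimethylsilyloxy)-5-[(E)-2-(3,4-dimethoxyphenyl)ethenyl]-4-hydroxyphenyl}prop-2-enoate | COc1ccc(/C=C/c2cc(/C=C/C(=O)OC)cc(O[Si](C)(C)C(C)(C)C)c2O)cc1OC | intermediate
8 | formaldehyde (charged as paraformaldehyde, cracked to the monomer by the acid) | C=O | starting material
9 | benzylic cation from 7 and protonated formaldehyde: methyl (E)-3-{3-(tert-butyldimethylsilyloxy)-5-[(2S)-1-(3,4-dimethoxyphenyl)-3-hydroxypropan-1-ylium-2-yl]-4-hydroxyphenyl}prop-2-enoate, paired with the chiral anion | COc1ccc([CH+][C@H](CO)c2cc(/C=C/C(=O)OC)cc(O[Si](C)(C)C(C)(C)C)c2O)cc1OC | intermediate (not isolated)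
10 | methyl (E)-3-[(2R,3S)-7-(tert-butyldimethylsilyloxy)-2-(3,4-dimethoxyphenyl)-3-(hydroxymethyl)-2,3-dihydro-1-benzofuran-5-yl]prop-2-enoate (2,3-trans) | COc1ccc([C@@H]2Oc3c(O[Si](C)(C)C(C)(C)C)cc(/C=C/C(=O)OC)cc3[C@H]2CO)cc1OC | intermediate
11 | methyl (E)-3-[(2R,3S)-2-(3,4-dimethoxyphenyl)-7-hydroxy-3-(hydroxymethyl)-2,3-dihydro-1-benzofuran-5-yl]prop-2-enoate | COc1ccc([C@@H]2Oc3c(O)cc(/C=C/C(=O)OC)cc3[C@H]2CO)cc1OC | intermediate (not isolated)
12 | (E)-3-[(2R,3S)-2-(3,4-dimethoxyphenyl)-7-hydroxy-3-(hydroxymethyl)-2,3-dihydro-1-benzofuran-5-yl]prop-2-enoic acid | COc1ccc([C@@H]2Oc3c(O)cc(/C=C/C(=O)O)cc3[C@H]2CO)cc1OC | target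

**Step count**

Total steps: 6. Longest linear sequence: 6 steps (1 → 2 → 4 → 5 → 7 → 10 → 12).

**Steps most likely to fail**

1. Step 5 (the new method). What may go wrong:
- plain protonation of the stilbene followed by phenol closure, which would build the ring without the one-carbon arm;
- capture of the cation by a second formaldehyde;
- C–C bond formation at the wrong alkene carbon;
- weak facial control by the anion.

Fallback, known reactions only (Evans aldol, then acid-mediated closure), setting out from 4 and returning to the route at 11. Both phenols of 4 are silylated (TBSOTf, 2,6-lutidine, CH2Cl2) to give methyl (E)-3-[3,4-bis(tert-butyldimethylsilyloxy)-5-iodophenyl]prop-2-enoate F1. Negishi-type coupling with the Reformatsky reagent BrZnCH2CO2tBu (Pd(dba)2 as the zerovalent palladium source, XPhos, THF, 50 °C) gives tert-butyl 2-{2,3-bis(tert-butyldimethylsilyloxy)-5-[(E)-3-methoxy-3-oxoprop-1-en-1-yl]phenyl}acetate F2. Anhydrous TFA in CH2Cl2 at 0 °C releases 2-{2,3-bis(tert-butyldimethylsilyloxy)-5-[(E)-3-methoxy-3-oxoprop-1-en-1-yl]phenyl}acetic acid F3. Its mixed pivalic anhydride (PivCl, Et3N) acylates (R)-4-benzyloxazolidin-2-one in the presence of LiCl to give methyl (E)-3-{3-[2-((R)-4-benzyl-2-oxooxazolidin-3-yl)-2-oxoethyl]-4,5-bis(tert-butyldimethylsilyloxy)phenyl}prop-2-enoate F4. The dibutylboron Z-enolate (Bu2BOTf, iPr2NEt, CH2Cl2, −78 °C) adds to 3,4-dimethoxybenzaldehyde to give the Evans syn aldol methyl (E)-3-{3-[(2R,3R)-1-((R)-4-benzyl-2-oxooxazolidin-3-yl)-3-(3,4-dimethoxyphenyl)-3-hydroxy-1-oxopropan-2-yl]-4,5-bis(tert-butyldimethylsilyloxy)phenyl}prop-2-enoate F5, in which the auxiliary fixes the arylacetate carbon that becomes C3. NaBH4 in THF/H2O cleaves the imide reductively, without touching the methyl acrylate, to methyl (E)-3-{3,4-bis(tert-butyldimethylsilyloxy)-5-[(1R,2S)-1-(3,4-dimethoxyphenyl)-1,3-dihydroxypropan-2-yl]phenyl}prop-2-enoate F6. Bu4NF buffered with AcOH frees the catechol, methyl (E)-3-{5-[(1R,2S)-1-(3,4-dimethoxyphenyl)-1,3-dihydroxypropan-2-yl]-3,4-dihydroxyphenyl}prop-2-enoate F7. Catalytic p-TsOH in CH2Cl2 then ionises the dimethoxybenzylic alcohol and the ortho phenol closes the ring trans to CH2OH, giving 11, which is saponified to 12 as in step 6.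

2. Step 3. What may go wrong: silylation on both oxygens or on the hindered one, and scrambling by silyl migration, leaving a mixture that is hard to separate.

Fallback, setting out from 2 and returning at 5; the two oxygens are told apart at the aldehyde stage by leaving-group ability instead of by sterics. Exhaustive silylation of 2 (TBSOTf, 2,6-lutidine, CH2Cl2) gives 3,4-bis(tert-butyldimethylsilyloxy)-5-iodobenzaldehyde F8. The silyl ether para to the formyl group, whose phenoxide is by far the better leaving group, is cleaved selectively (catalytic LiOAc, moist DMF, rt) to give 3-(tert-butyldimethylsilyloxy)-4-hydroxy-5-iodobenzaldehyde F9. Wittig olefination with ylide 3 in toluene then gives 5.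

3. Step 4. What may go wrong:
- inhibition of the catalyst by the ortho phenoxide;
- loss or migration of the silyl group in hot amine base;
- arylation at the internal carbon of the electron-rich styrene.

Fallback, setting out from 4 and returning at 7, with the catechol masked as esters during the coupling. Acetylation of 4 (Ac2O, pyridine) gives methyl (E)-3-(3,4-diacetoxy-5-iodophenyl)prop-2-enoate F10. Heck coupling with 6 (Pd(OAc)2, P(o-tol)3, Et3N, DMF, 90 °C) gives methyl (E)-3-{3,4-diacetoxy-5-[(E)-2-(3,4-dimethoxyphenyl)ethenyl]phenyl}prop-2-enoate F11. K2CO3 in degassed MeOH at 0 °C removes both acetates to give methyl (E)-3-{3,4-dihydroxy-5-[(E)-2-(3,4-dimethoxyphenyl)ethenyl]phenyl}prop-2-enoate F12. Mono-silylation (TBSCl, imidazole, DMF) at the hydroxyl that is not flanked by the styryl group then gives 7.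

**Further compounds**

F1 | step 5 | methyl (E)-3-[3,4-bis(tert-butyldimethylsilyloxy)-5-iodophenyl]prop-2-enoate | COC(=O)/C=C/c1cc(O[Si](C)(C)C(C)(C)C)c(O[Si](C)(C)C(C)(C)C)c(I)c1
F2 | step 5 | tert-butyl 2-{2,3-bis(tert-butyldimethylsilyloxy)-5-[(E)-3-methoxy-3-oxoprop-1-en-1-yl]phenyl}acetate | COC(=O)/C=C/c1cc(CC(=O)OC(C)(C)C)c(O[Si](C)(C)C(C)(C)C)c(O[Si](C)(C)C(C)(C)C)c1
F3 | step 5 | 2-{2,3-bis(tert-butyldimethylsilyloxy)-5-[(E)-3-methoxy-3-oxoprop-1-en-1-yl]phenyl}acetic acid | COC(=O)/C=C/c1cc(CC(=O)O)c(O[Si](C)(C)C(C)(C)C)c(O[Si](C)(C)C(C)(C)C)c1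
F4 | step 5 | methyl (E)-3-{3-[2-((R)-4-benzyl-2-oxooxazolidin-3-yl)-2-oxoethyl]-4,5-bis(tert-butyldimethylsilyloxy)phenyl}prop-2-enoate | COC(=O)/C=C/c1cc(CC(=O)N2[C@H](Cc3ccccc3)COC2=O)c(O[Si](C)(C)C(C)(C)C)c(O[Si](C)(C)C(C)(C)C)c1
F5 | step 5 | methyl (E)-3-{3-[(2R,3R)-1-((R)-4-benzyl-2-oxooxazolidin-3-yl)-3-(3,4-dimethoxyphenyl)-3-hydroxy-1-oxopropan-2-yl]-4,5-bis(tert-butyldimethylsilyloxy)phenyl}prop-2-enoate | COC(=O)/C=C/c1cc([C@@H](C(=O)N2[C@H](Cc3ccccc3)COC2=O)[C@@H](O)c2ccc(OC)c(OC)c2)c(O[Si](C)(C)C(C)(C)C)c(O[Si](C)(C)C(C)(C)C)c1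
F6 | step 5 | methyl (E)-3-{3,4-bis(tert-butyldimethylsilyloxy)-5-[(1R,2S)-1-(3,4-dimethoxyphenyl)-1,3-dihydroxypropan-2-yl]phenyl}prop-2-enoate | COC(=O)/C=C/c1cc([C@@H](CO)[C@@H](O)c2ccc(OC)c(OC)c2)c(O[Si](C)(C)C(C)(C)C)c(O[Si](C)(C)C(C)(C)C)c1
F7 | step 5 | methyl (E)-3-{5-[(1R,2S)-1-(3,4-dimethoxyphenyl)-1,3-dihydroxypropan-2-yl]-3,4-dihydroxyphenyl}prop-2-enoate | COC(=O)/C=C/c1cc([C@@H](CO)[C@@H](O)c2ccc(OC)c(OC)c2)c(O)c(O)c1
F8 | step 3 | 3,4-bis(tert-butyldimethylsilyloxy)-5-iodobenzaldehyde | O=Cc1cc(O[Si](C)(C)C(C)(C)C)c(O[Si](C)(C)C(C)(C)C)c(I)c1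
F9 | step 3 | 3-(tert-butyldimethylsilyloxy)-4-hydroxy-5-iodobenzaldehyde | O=Cc1cc(O[Si](C)(C)C(C)(C)C)c(O)c(I)c1
F10 | step 4 | methyl (E)-3-(3,4-diacetoxy-5-iodophenyl)prop-2-enoate | COC(=O)/C=C/c1cc(OC(C)=O)c(OC(C)=O)c(I)c1
F11 | step 4 | methyl (E)-3-{3,4-diacetoxy-5-[(E)-2-(3,4-dimethoxyphenyl)ethenyl]phenyl}prop-2-enoate | COc1ccc(/C=C/c2cc(/C=C/C(=O)OC)cc(OC(C)=O)c2OC(C)=O)cc1OC
F12 | step 4 | methyl (E)-3-{3,4-dihydroxy-5-[(E)-2-(3,4-dimethoxyphenyl)ethenyl]phenyl}prop-2-enoate | COc1ccc(/C=C/c2cc(/C=C/C(=O)OC)cc(O)c2O)cc1OC
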